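**Retrosynthetic overview**

- The target is reached from its 5,7-di-O-benzyl ether by hydrogenolysis, so the chromone is built with both phenols masked.
- The plan rests on ring A: the bonds O1–C8a and C4–C4a leave neighbouring carbons, with C4a ortho and C8a meta to the C5 oxygen. This is the pattern in which a nucleophile (meta carbon) and an electrophile (ortho carbon) add across the strained bond of a 3-alkoxybenzyne.
- Both bonds are cut together. Ring A becomes 3,5-bis(benzyloxy)-4-methoxybenzyne, released from its 2-silylaryl triflate. C2, C3 with its aryl group and C4 come as the enolate of methyl 3-hydroxy-2-(2,3,4-trimethoxyphenyl)acrylate. The pyranone (ring C) is the only ring formed; rings A and B are bought.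
- The silylaryl triflate comes from the symmetric 3,5-bis(benzyloxy)-4-methoxyphenol (bromination, O-silylation, retro-Brook shift, triflation), and the phenol from methyl 3,5-dihydroxy-4-methoxybenzoate (benzylation, reduction, oxidation, Dakin-type oxidation).
- The enol ester comes from 2,3,4-trimethoxyphenylacetic acid by esterification and Claisen formylation with methyl formate.

Key step: step 10

Remark: compound 15 is a mixture of tautomers (aldehyde and enols) that share one enolate; it is drawn as the hydrogen-bonded Z-enol.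

**Route**

Step 1
Reactants: 1 methyl 3,5-dihydroxy-4-methoxybenzoate
Product: 2 methyl 3,5-bis(benzyloxy)-4-methoxybenzoate
Conditions: BnBr (2.4 equiv), K2CO3, DMF, 60 °C
Reagents that add atoms: benzyl bromide, BrCc1ccccc1
Why: Williamson ether synthesis, in which both phenoxides formed by K2CO3 displace bromide from benzyl bromide while the methyl ester is untouched.

Step 2
Reactants: 2 methyl 3,5-bis(benzyloxy)-4-methoxybenzoate
Product: 3 [3,5-bis(benzyloxy)-4-methoxyphenyl]methanol
Conditions: LiAlH4, THF, 0 °C to rt
Reagents that add atoms: none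
Why: Hydride reduction of an aryl ester to the benzylic alcohol with LiAlH4, to which the benzyl and methyl aryl ethers are inert.

Step 3
Reactants: 3 [3,5-bis(benzyloxy)-4-methoxyphenyl]methanol
Product: 4 3,5-bis(benzyloxy)-4-methoxybenzaldehyde
Conditions: activated MnO2, CH2Cl2, rt
Reagents that add atoms: none
Why: Selective oxidation of a benzylic alcohol with MnO2, which should stop cleanly at the aldehyde.

Step 4
Reactants: 4 3,5-bis(benzyloxy)-4-methoxybenzaldehyde
Product: 6 3,5-bis(benzyloxy)-4-methoxyphenol, via aryl formate 5 (not isolated)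
Conditions: mCPBA, CH2Cl2, 0 °C to rt; then K2CO3 (cat.), MeOH, rt
Reagents that add atoms: meta-chloroperoxybenzoic acid, O=C(OO)c1cccc(Cl)c1
Why: Dakin-type Baeyer–Villiger oxidation, in which the electron-rich trialkoxyaryl group migrates in the Criegee intermediate to give formate 5, which methanolysis cleaves to the phenol.

Step 5
Reactants: 6 3,5-bis(benzyloxy)-4-methoxyphenol
Product: 7 3,5-bis(benzyloxy)-2-bromo-4-methoxyphenol
Conditions: NBS (1.0 equiv), CH2Cl2, −78 °C to 0 °C
Reagents that add atoms: N-bromosuccinimide, O=C1CCC(=O)N1Br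
Why: Electrophilic aromatic bromination; the para position is blocked and the two free positions ortho to the hydroxyl group are equivalent by symmetry, so one equivalent of NBS at low temperature should give a single monobromide.

Step 6
Reactants: 7 3,5-bis(benzyloxy)-2-bromo-4-methoxyphenol
Product: 8 [3,5-bis(benzyloxy)-2-bromo-4-methoxyphenoxy]trimethylsilane
Conditions: HMDS, THF, 65 °C; concentrate
Reagents that add atoms: hexamethyldisilazane, C[Si](C)(C)N[Si](C)(C)C
Why: O-Silylation of the phenol with hexamethyldisilazane, driven by loss of ammonia, gives the silyl ether needed for the migration.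

Step 7
Reactants: 8 [3,5-bis(benzyloxy)-2-bromo-4-methoxyphenoxy]trimethylsilane
Product: 11 3,5-bis(benzyloxy)-4-methoxy-2-(trimethylsilyl)phenyl trifluoromethanesulfonate, via aryllithium 9 (not isolated), via lithium phenoxide 10 (not isolated)
Conditions: n-BuLi (1.1 equiv), THF, −78 °C; then Tf2O (1.2 equiv), −78 °C
Reagents that add atoms: trifluoromethanesulfonic anhydride, O=S(=O)(OS(=O)(=O)C(F)(F)F)C(F)(F)F
Why: Bromine–lithium exchange gives aryllithium 9, which undergoes the 1,3 O-to-C silyl shift (retro-Brook rearrangement) to phenoxide 10, and O-triflation of 10 with Tf2O gives the silylaryl triflate.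

Step 8
Reactants: 12 2,3,4-trimethoxyphenylacetic acid
Product: 13 methyl 2-(2,3,4-trimethoxyphenyl)acetate
Conditions: MeOH, H2SO4 (cat.), reflux
Reagents that add atoms: methanol, CO
Why: Fischer esterification of the arylacetic acid in excess methanol.

Step 9
Reactants: 13 methyl 2-(2,3,4-trimethoxyphenyl)acetate; 14 methyl formate
Product: 15 methyl (Z)-3-hydroxy-2-(2,3,4-trimethoxyphenyl)acrylate
Conditions: NaH, HCO2Me (excess), THF, 0 °C to rt; then 1 M HCl
Reagents that add atoms: methyl formate, COC=O
Why: Crossed Claisen condensation (formylation), in which the ester enolate attacks methyl formate, which has no alpha-hydrogen, and deprotonation of the product drives the equilibrium before acidification releases the enol.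

Step 10
Reactants: 11 3,5-bis(benzyloxy)-4-methoxy-2-(trimethylsilyl)phenyl trifluoromethanesulfonate; 15 methyl (Z)-3-hydroxy-2-(2,3,4-trimethoxyphenyl)acrylate
Product: 18 5,7-bis(benzyloxy)-6-methoxy-3-(2,3,4-trimethoxyphenyl)-4H-chromen-4-one, via benzyne 16 (not isolated), via aryl caesium adduct 17 (not isolated)
Conditions: 15 (1.5 equiv), CsF (4 equiv), THF, 65 °C
Reagents that add atoms: none
Why: Proposed new method: fluoride removes the silyl group of 11 and triflate leaves to give aryne 16, whose C3 benzyloxy group polarises the strained bond so that the caesium enolate of 15 should attack through oxygen at the distal carbon (future C8a) while the negative charge develops on the carbon next to that benzyloxy group (future C4a), giving 17. The closest known reactions are the fluoride-mediated aryne annulation of salicylate esters to xanthones (O-arylation, then intramolecular acyl capture) and the aryne acyl-alkylation of beta-keto esters; a formylacetate enolate has not been shown in this role. The pyranone closes by 6-exo-trig attack of the C4a carbanion on the ester carbonyl with loss of methoxide, so C4–C4a forms after O1–C8a. No stereocentre is created. Two selectivities are needed: addition at C8a, which the inductive effect of the adjacent 5-benzyloxy group should enforce as in other 3-alkoxyarynes, and O- over C-arylation of the ambident enolate, which the fully substituted, aryl-shielded alpha-carbon, the caesium counter-ion and the chelated Z geometry (ester cis to the enolate oxygen, so the anion of 17 can reach the carbonyl) favour but do not guarantee. THF is chosen over MeCN so that the aryl anion is less likely to be protonated before it cyclises.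

Step 11
Reactants: 18 5,7-bis(benzyloxy)-6-methoxy-3-(2,3,4-trimethoxyphenyl)-4H-chromen-4-one
Product: 19 5,7-dihydroxy-6-methoxy-3-(2,3,4-trimethoxyphenyl)-4H-chromen-4-one
Conditions: H2 (1 atm), 10% Pd/C, EtOAc–MeOH, rt
Reagents that add atoms: none
Why: Catalytic hydrogenolysis of the two benzyl aryl ethers over Pd/C at ambient pressure, stopped after uptake of two equivalents so that the chromone C2–C3 double bond and the methyl ethers are kept.

**Compound list**

1 | methyl 3,5-dihydroxy-4-methoxybenzoate | COC(=O)c1cc(O)c(OC)c(O)c1 | starting material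
2 | methyl 3,5-bis(benzyloxy)-4-methoxybenzoate | COC(=O)c1cc(OCc2ccccc2)c(OC)c(OCc2ccccc2)c1 | intermediate
3 | [3,5-bis(benzyloxy)-4-methoxyphenyl]methanol | COc1c(OCc2ccccc2)cc(CO)cc1OCc1ccccc1 | intermediate
4 | 3,5-bis(benzyloxy)-4-methoxybenzaldehyde | COc1c(OCc2ccccc2)cc(C=O)cc1OCc1ccccc1 | intermediate
5 | 3,5-bis(benzyloxy)-4-methoxyphenyl formate (not isolated) | COc1c(OCc2ccccc2)cc(OC=O)cc1OCc1ccccc1 | intermediate
6 | 3,5-bis(benzyloxy)-4-methoxyphenol | COc1c(OCc2ccccc2)cc(O)cc1OCc1ccccc1 | intermediate
7 | 3,5-bis(benzyloxy)-2-bromo-4-methoxyphenol | COc1c(OCc2ccccc2)cc(O)c(Br)c1OCc1ccccc1 | intermediate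
8 | [3,5-bis(benzyloxy)-2-bromo-4-methoxyphenoxy]trimethylsilane | COc1c(OCc2ccccc2)cc(O[Si](C)(C)C)c(Br)c1OCc1ccccc1 | intermediate
9 | [2,4-bis(benzyloxy)-3-methoxy-6-(trimethylsilyloxy)phenyl]lithium (not isolated) | COc1c(OCc2ccccc2)cc(O[Si](C)(C)C)c([Li])c1OCc1ccccc1 | intermediate
10 | lithium 3,5-bis(benzyloxy)-4-methoxy-2-(trimethylsilyl)phenoxide (not isolated) | COc1c(OCc2ccccc2)cc([O-])c([Si](C)(C)C)c1OCc1ccccc1.[Li+] | intermediate
11 | 3,5-bis(benzyloxy)-4-methoxy-2-(trimethylsilyl)phenyl trifluoromethanesulfonate | COc1c(OCc2ccccc2)cc(OS(=O)(=O)C(F)(F)F)c([Si](C)(C)C)c1OCc1ccccc1 | intermediate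
12 | 2,3,4-trimethoxyphenylacetic acid | COc1ccc(CC(=O)O)c(OC)c1OC | starting material
13 | methyl 2-(2,3,4-trimethoxyphenyl)acetate | COC(=O)Cc1ccc(OC)c(OC)c1OC | intermediate
14 | methyl formate | COC=O | starting material
15 | methyl (Z)-3-hydroxy-2-(2,3,4-trimethoxyphenyl)acrylate | COC(=O)/C(=C\O)c1ccc(OC)c(OC)c1OC | intermediate
16 | 3,5-bis(benzyloxy)-4-methoxybenzyne (1,2-didehydro arene, not isolated) | COC1=C(OCc2ccccc2)C#CC=C1OCc1ccccc1 | intermediate
17 | methyl (Z)-3-[3,5-bis(benzyloxy)-2-caesio-4-methoxyphenoxy]-2-(2,3,4-trimethoxyphenyl)acrylate (not isolated) | COC(=O)/C(=C\OC1=CC(OCc2ccccc2)=C(OC)C(OCc2ccccc2)=[C-]1)c1ccc(OC)c(OC)c1OC.[Cs+] | intermediate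
18 | 5,7-bis(benzyloxy)-6-methoxy-3-(2,3,4-trimethoxyphenyl)-4H-chromen-4-one | COc1ccc(-c2coc3cc(OCc4ccccc4)c(OC)c(OCc4ccccc4)c3c2=O)c(OC)c1OC | intermediate
19 | 5,7-dihydroxy-6-methoxy-3-(2,3,4-trimethoxyphenyl)-4H-chromen-4-one | COc1ccc(-c2coc3cc(O)c(OC)c(O)c3c2=O)c(OC)c1OC | target

**Step count**

Total: 11 steps. Longest linear sequence: 9 steps (steps 1–7, 10, 11); steps 8 and 9 form the second branch.

**Steps most likely to fail**

1. Step 10 (proposed new method). The enolate may add to the aryne through carbon, which would lead on to formal insertion into the C–C bond instead of the chromone. The aryl anion may also be protonated before it reaches the ester, or O-arylation may take place from the extended enolate geometry, leaving the ester out of reach.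
Fallback by known chemistry, from bromophenol 7 and acid 12, returning at 18 (deoxybenzoin route). Bromophenol 7 is protected with MOMCl and iPr2NEt in CH2Cl2 as 1,3-bis(benzyloxy)-4-bromo-2-methoxy-5-(methoxymethoxy)benzene F1. Acid 12 is converted with carbonyldiimidazole and then MeNHOMe·HCl into N-methoxy-N-methyl-2-(2,3,4-trimethoxyphenyl)acetamide F2. Bromine–lithium exchange on F1 (n-BuLi, THF, −78 °C) and acylation by F2 should give 1-[2,4-bis(benzyloxy)-3-methoxy-6-(methoxymethoxy)phenyl]-2-(2,3,4-trimethoxyphenyl)ethan-1-one F3. HCl in MeOH removes the acetal to give 1-[2,4-bis(benzyloxy)-6-hydroxy-3-methoxyphenyl]-2-(2,3,4-trimethoxyphenyl)ethan-1-one F4. Heating F4 with DMF dimethyl acetal in toluene forms (E)-1-[2,4-bis(benzyloxy)-6-hydroxy-3-methoxyphenyl]-3-(dimethylamino)-2-(2,3,4-trimethoxyphenyl)prop-2-en-1-one F5, which is not isolated and closes with loss of dimethylamine to chromone 18. The free hydroxyl group of F4 derives from the original phenol, so the 6-methoxy pattern is fixed without ambiguity.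

2. Step 7. The carbanion of 9 sits between two oxygen substituents. The silyl shift may be outrun by proton abstraction from a benzylic position or the solvent, and the crowded phenoxide may be triflated incompletely.
Fallback from phenol 6, returning at 11, by carbamate-directed ortho-metalation with external silylation. Phenol 6 and isopropyl isocyanate (Et3N, CH2Cl2) give 3,5-bis(benzyloxy)-4-methoxyphenyl N-isopropylcarbamate F6. In-situ N-silylation (TBSOTf, TMEDA, Et2O), ortho-lithiation (n-BuLi, −78 °C), quench with TMSCl and acidic work-up should give 3,5-bis(benzyloxy)-4-methoxy-2-(trimethylsilyl)phenyl N-isopropylcarbamate F7; the two ortho positions are equivalent. Et2NH and DBU in MeCN at 40 °C release 3,5-bis(benzyloxy)-4-methoxy-2-(trimethylsilyl)phenol F8 in the flask, and PhNTf2 added to the same pot converts it into triflate 11.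

3. Step 11. Hydrogen may also add to the C2–C3 double bond of the chromone before the second benzyl group has gone, and the hydrogen-bond-free, peri-positioned 5-O-benzyl group may cleave slowly.
Fallback from 18 directly to 19 by non-reductive Lewis-acid debenzylation: BCl3 with pentamethylbenzene as cation scavenger in CH2Cl2 at −78 °C, which should spare the aryl methyl ethers and the enone. This fallback makes no new compound (F0).

**Further compounds**

F1 | step 10 | 1,3-bis(benzyloxy)-4-bromo-2-methoxy-5-(methoxymethoxy)benzene | COCOc1cc(OCc2ccccc2)c(OC)c(OCc2ccccc2)c1Br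
F2 | step 10 | N-methoxy-N-methyl-2-(2,3,4-trimethoxyphenyl)acetamide | CON(C)C(=O)Cc1ccc(OC)c(OC)c1OC
F3 | step 10 | 1-[2,4-bis(benzyloxy)-3-methoxy-6-(methoxymethoxy)phenyl]-2-(2,3,4-trimethoxyphenyl)ethan-1-one | COCOc1cc(OCc2ccccc2)c(OC)c(OCc2ccccc2)c1C(=O)Cc1ccc(OC)c(OC)c1OC
F4 | step 10 | 1-[2,4-bis(benzyloxy)-6-hydroxy-3-methoxyphenyl]-2-(2,3,4-trimethoxyphenyl)ethan-1-one | COc1ccc(CC(=O)c2c(O)cc(OCc3ccccc3)c(OC)c2OCc2ccccc2)c(OC)c1OC
F5 | step 10 | (E)-1-[2,4-bis(benzyloxy)-6-hydroxy-3-methoxyphenyl]-3-(dimethylamino)-2-(2,3,4-trimethoxyphenyl)prop-2-en-1-one | CN(C)/C=C(\c1ccc(OC)c(OC)c1OC)C(=O)c1c(O)cc(OCc2ccccc2)c(OC)c1OCc1ccccc1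
F6 | step 7 | 3,5-bis(benzyloxy)-4-methoxyphenyl N-isopropylcarbamate | CC(C)NC(=O)Oc1cc(OCc2ccccc2)c(OC)c(OCc2ccccc2)c1
F7 | step 7 | 3,5-bis(benzyloxy)-4-methoxy-2-(trimethylsilyl)phenyl N-isopropylcarbamate | CC(C)NC(=O)Oc1cc(OCc2ccccc2)c(OC)c(OCc2ccccc2)c1[Si](C)(C)C
F8 | step 7 | 3,5-bis(benzyloxy)-4-methoxy-2-(trimethylsilyl)phenol | COc1c(OCc2ccccc2)cc(O)c([Si](C)(C)C)c1OCc1ccccc1
F0 | step 11 | none | none
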